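## Retrosynthetic overview

- The target is opened at its two gallate esters, at the C5 silyl ether and at all benzyl ethers. This leads back to a 2,3-trans flavan whose ring C is closed last, at O1–C2, by Mitsunobu inversion of a benzylic alcohol.
- The strategy rests on ring A, a 1,3,5-trioxygenated benzene whose three oxygens must be told apart (O1 on C8a, free OH on C5, gallate oxygen on C7) and whose C4a carries the C4 methylene. Ring A is built by benzannulation of 3-(methoxymethoxy)cyclobutenone with a chain-bearing siloxyalkyne, forming C4a–C8a, C5–C6 and C8–C8a.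
- In that step the ketene oxygen becomes the free 8a-OH, the alkyne oxygen the 5-OTIPS and the cyclobutenone oxygen the 7-OMOM.
- The siloxyalkyne comes from a terminal alkyne, made by acetylide displacement of a primary triflate. The C2/C3 stereocentres come from an Evans syn glycolate aldol on protected 3,4-dihydroxybenzaldehyde.
- Ring order: ring B (bought), then ring A (benzannulation), then ring C (Mitsunobu).

Key step: step 12

Assumption: benzyloxyacetyl chloride, 3-ethoxycyclobut-2-en-1-one and 3,4,5-tris(benzyloxy)benzoic acid (perbenzylated gallic acid) are taken as purchased; the target is the (2R,3S), 2,3-trans flavan shown by the SMILES.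

## Route

Step 1
Reactants: 1 3,4-dihydroxybenzaldehyde
Product: 2 3-hydroxy-4-(methoxymethoxy)benzaldehyde
Conditions: MOMCl (1.05 equiv), K2CO3, acetone, 0 °C → rt
Reagents that add atoms: chloromethyl methyl ether, COCCl
Why: The 4-OH, para to the formyl group, is the more acidic phenol, so its phenoxide should be alkylated selectively (Williamson-type O-alkylation).

Step 2
Reactants: 2 3-hydroxy-4-(methoxymethoxy)benzaldehyde
Product: 3 3-(benzyloxy)-4-(methoxymethoxy)benzaldehyde
Conditions: BnBr, K2CO3, DMF, rt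
Reagents that add atoms: benzyl bromide, BrCc1ccccc1
Why: Williamson etherification of the remaining 3-OH under conditions that leave the aldehyde and the MOM ether untouched.

Step 3
Reactants: 4 (R)-4-benzyl-2-oxazolidinone; 5 benzyloxyacetyl chloride
Product: 7 (R)-4-benzyl-3-[(benzyloxy)acetyl]oxazolidin-2-one, via N-lithio oxazolidinone 6 (not isolated)
Conditions: n-BuLi, THF, −78 °C; then 5, −78 → 0 °C
Reagents that add atoms: none
Why: N-acylation of the lithiated oxazolidinone by the acid chloride gives the glycolate imide.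

Step 4
Reactants: 7 (R)-4-benzyl-3-[(benzyloxy)acetyl]oxazolidin-2-one; 3 3-(benzyloxy)-4-(methoxymethoxy)benzaldehyde
Product: 10 (R)-4-benzyl-3-[(2R,3S)-2-(benzyloxy)-3-[3-(benzyloxy)-4-(methoxymethoxy)phenyl]-3-hydroxypropanoyl]oxazolidin-2-one, via boron enolate 8 (not isolated), via boron aldolate 9 (not isolated)
Conditions: Bu2BOTf, Et3N, CH2Cl2, −78 → 0 °C; then 3, −78 → 0 °C; pH 7 buffer, MeOH, H2O2, 0 °C
Reagents that add atoms: none
Why: Evans syn glycolate aldol, in which the Z-boron enolate reacts through a closed chair transition state and the (R)-benzyl group of the auxiliary shields one enolate face, setting the (2R,3S) pair (future C3 with its final configuration and future C2 with the configuration that is inverted in step 14).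

Step 5
Reactants: 10 syn aldol adduct
Product: 11 (R)-4-benzyl-3-[(2R,3S)-2-(benzyloxy)-3-[3-(benzyloxy)-4-(methoxymethoxy)phenyl]-3-(triethylsilyloxy)propanoyl]oxazolidin-2-one
Conditions: TESCl, imidazole, DMAP (cat.), DMF, rt
Reagents that add atoms: chlorotriethylsilane, CC[Si](Cl)(CC)CC
Why: Silylation of the secondary benzylic alcohol under non-Lewis-acidic conditions that spare the aryl MOM ether.

Step 6
Reactants: 11 TES-protected imide
Product: 12 (2S,3S)-2-(benzyloxy)-3-[3-(benzyloxy)-4-(methoxymethoxy)phenyl]-3-(triethylsilyloxy)propan-1-ol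
Conditions: LiBH4, MeOH (1 equiv), THF, 0 °C
Reagents that add atoms: none
Why: Reductive cleavage of the N-acyl oxazolidinone by LiBH4 gives the primary alcohol and returns the auxiliary without epimerising the α-alkoxy centre.

Step 7
Reactants: 12 primary alcohol
Product: 13 (2S,3S)-2-(benzyloxy)-3-[3-(benzyloxy)-4-(methoxymethoxy)phenyl]-3-(triethylsilyloxy)propyl trifluoromethanesulfonate
Conditions: Tf2O, 2,6-lutidine, CH2Cl2, −78 °C; cold aqueous work-up, used crude
Reagents that add atoms: trifluoromethanesulfonic anhydride, O=S(=O)(OS(=O)(=O)C(F)(F)F)C(F)(F)F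
Why: O-sulfonylation of the primary alcohol at low temperature with a hindered base gives a leaving group reactive enough for SN2 at a β-branched carbon.

Step 8
Reactants: 13 primary triflate
Product: 15 (4S,5S)-4-(benzyloxy)-5-[3-(benzyloxy)-4-(methoxymethoxy)phenyl]-5-(triethylsilyloxy)pent-1-yne, via TMS-alkyne 14 (not isolated)
Conditions: Me3SiC≡CLi (from Me3SiC≡CH, n-BuLi), THF/DMPU, −78 → −20 °C; then MeOH, K2CO3 (cat.), rt
Reagents that add atoms: ethynyltrimethylsilane (as its lithium salt), C#C[Si](C)(C)C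
Why: SN2 displacement of the primary triflate by the lithium acetylide followed by methanolysis of the C–Si bond gives the terminal alkyne, with both stereocentres as spectators.

Step 9
Reactants: 15 terminal alkyne
Product: 18 (4S,5S)-4-(benzyloxy)-5-[3-(benzyloxy)-4-(methoxymethoxy)phenyl]-5-(triethylsilyloxy)-1-(triisopropylsilyloxy)pent-1-yne, via lithium acetylide 16 (not isolated), via lithium ynolate 17 (not isolated)
Conditions: LiN(SiMe3)2, THF, −78 °C; LiOOt-Bu (from t-BuOOH, LiN(SiMe3)2), −78 → 0 °C; TIPSOTf, −78 → 0 °C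
Reagents that add atoms: tert-butyl hydroperoxide (as its lithium salt), CC(C)(C)OO; triisopropylsilyl trifluoromethanesulfonate, CC(C)[Si](OS(=O)(=O)C(F)(F)F)(C(C)C)C(C)C
Why: Electrophilic oxygen transfer from lithium tert-butyl peroxide to the lithium acetylide gives the ynolate, which the bulky silyl triflate should capture on oxygen to give the siloxyalkyne (alkynyllithium oxidation and O-silylation).

Step 10
Reactants: 19 3-ethoxycyclobut-2-en-1-one
Product: 20 cyclobutane-1,3-dione
Conditions: 1 M HCl (aq), THF, 0 °C → rt; used at once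
Reagents that add atoms: water, O
Why: Acid hydrolysis of the vinylogous ester (enol ether) releases the enolised 1,3-dione.

Step 11
Reactants: 20 cyclobutane-1,3-dione
Product: 21 3-(methoxymethoxy)cyclobut-2-en-1-one
Conditions: MOMCl, i-Pr2NEt, CH2Cl2, −20 → 0 °C
Reagents that add atoms: chloromethyl methyl ether, COCCl
Why: O-alkylation of the enolised cyclic 1,3-dione by the hard electrophile MOMCl gives the vinylogous MOM ester.

Step 12
Reactants: 21 3-(methoxymethoxy)cyclobut-2-en-1-one; 18 siloxyalkyne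
Product: 26 2-[(2S,3S)-2-(benzyloxy)-3-[3-(benzyloxy)-4-(methoxymethoxy)phenyl]-3-(triethylsilyloxy)propyl]-5-(methoxymethoxy)-3-(triisopropylsilyloxy)phenol, via vinylketene 22 (not isolated), via vinylcyclobutenone 23 (not isolated), via dienylketene 24 (not isolated), via cyclohexadienone 25 (not isolated)
Conditions: 21 (1.5 equiv), toluene, 110 °C, sealed tube
Reagents that add atoms: none
Why: Heating opens cyclobutenone 21 by 4π electrocyclic ring opening to the 3-alkoxy vinylketene 22, whose electrophilic ketene carbon (future C8a) is attacked by the nucleophilic chain-bearing carbon of the siloxyalkyne (future C4a) in a [2+2] cycloaddition that also joins C6 to C5, and the resulting vinylcyclobutenone 23 opens again to dienylketene 24, which closes and tautomerises through dienone 25 to phenol 26. This is the Danheiser benzannulation of a cyclobutenone with a siloxyalkyne to a resorcinol monosilyl ether, run here with a 3-alkoxycyclobutenone as the vinylketene source. Ring A is the only ring closed, by a thermal 6π electrocyclisation of the dienylketene that forms C8–C8a. No stereocentre is created in the product, since the sp3 ring carbon of 23 is lost on ring opening, and the two chain stereocentres are non-epimerisable ether carbons remote from the reacting atoms. The step needs regiocontrol only, which the polarity of the silyl ynol ether and of the ketene should secure, so that the ketene oxygen becomes the free 8a-OH, the alkyne oxygen the 5-OTIPS and the cyclobutenone oxygen the 7-OMOM para to the chain. The vinylogous-ester conjugation in 21 is expected to slow the first ring opening, which is why 110 °C and an excess of 21 are proposed.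

Step 13
Reactants: 26 ring A phenol
Product: 27 2-[(2S,3S)-2-(benzyloxy)-3-[3-(benzyloxy)-4-(methoxymethoxy)phenyl]-3-hydroxypropyl]-5-(methoxymethoxy)-3-(triisopropylsilyloxy)phenol
Conditions: AcOH/THF/H2O, rt
Reagents that add atoms: none
Why: Mild acidic hydrolysis should cleave the alkyl TES ether much faster than the aryl TIPS ether, the aryl MOM ethers or the benzyl ethers.

Step 14
Reactants: 27 benzylic alcohol with free 8a-OH
Product: 28 (2R,3S)-3-(benzyloxy)-2-[3-(benzyloxy)-4-(methoxymethoxy)phenyl]-7-(methoxymethoxy)-5-(triisopropylsilyloxy)chromane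
Conditions: PPh3, DIAD, toluene, −20 → 0 °C
Reagents that add atoms: none
Why: Intramolecular Mitsunobu etherification, in which the phenol displaces the benzylic oxyphosphonium in an SN2 6-exo-tet closure of ring C with inversion at C2 (S to R), giving the 2,3-trans flavan while C3 is untouched.

Step 15
Reactants: 28 bis-MOM flavan
Product: 29 (2R,3S)-3-(benzyloxy)-2-[3-(benzyloxy)-4-hydroxyphenyl]-5-(triisopropylsilyloxy)chroman-7-ol
Conditions: 2 M HCl (aq), MeOH/THF, 45 °C
Reagents that add atoms: none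
Why: Acid-catalysed acetal exchange with methanol removes both aryl MOM ethers and frees exactly the two phenols to be acylated (C7 and C4'), while the aryl TIPS ether and the benzyl ethers persist.

Step 16
Reactants: 29 7,4'-diphenol; 30 3,4,5-tris(benzyloxy)benzoic acid
Product: 31 (2R,3S)-3-(benzyloxy)-2-[3-(benzyloxy)-4-[3,4,5-tris(benzyloxy)benzoyloxy]phenyl]-5-(triisopropylsilyloxy)chroman-7-yl 3,4,5-tris(benzyloxy)benzoate
Conditions: 30 (2.4 equiv), DCC, DMAP (cat.), CH2Cl2, rt
Reagents that add atoms: none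
Why: Steglich esterification of the two free phenols; the C5, C3 and C3' oxygens are all blocked, so no regiochemical question arises.

Step 17
Reactants: 31 bis-gallate TIPS ether
Product: 32 (2R,3S)-3-(benzyloxy)-2-[3-(benzyloxy)-4-[3,4,5-tris(benzyloxy)benzoyloxy]phenyl]-5-hydroxychroman-7-yl 3,4,5-tris(benzyloxy)benzoate
Conditions: HF·pyridine, pyridine, THF, 0 °C → rt
Reagents that add atoms: none
Why: Fluoride-mediated Si–O cleavage under non-basic conditions frees the C5 phenol without transesterifying the aryl gallates.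

Step 18
Reactants: 32 octabenzyl ether
Product: 33 catechin 7,4'-di-O-gallate
Conditions: H2 (1 atm), Pd(OH)2/C, THF/MeOH, rt
Reagents that add atoms: none
Why: Neutral hydrogenolysis removes all eight benzyl ethers (C3, C3' and six on the galloyl rings) and should leave the aryl esters and the C2–O1 bond intact.

## Compound list

1 | 3,4-dihydroxybenzaldehyde | O=Cc1ccc(O)c(O)c1 | starting material
2 | 3-hydroxy-4-(methoxymethoxy)benzaldehyde | O=Cc1ccc(OCOC)c(O)c1 | intermediate
3 | 3-(benzyloxy)-4-(methoxymethoxy)benzaldehyde | O=Cc1ccc(OCOC)c(OCc2ccccc2)c1 | intermediate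
4 | (R)-4-benzyl-2-oxazolidinone | O=C1N[C@H](Cc2ccccc2)CO1 | starting material
5 | benzyloxyacetyl chloride | O=C(Cl)COCc1ccccc1 | starting material
6 | N-lithio-(R)-4-benzyl-2-oxazolidinone (not isolated) | [Li]N1[C@H](Cc2ccccc2)COC1=O | intermediate
7 | (R)-4-benzyl-3-[(benzyloxy)acetyl]oxazolidin-2-one | O=C(COCc1ccccc1)N1[C@H](Cc2ccccc2)COC1=O | intermediate
8 | (Z)-dibutylboron enolate of 7 (not isolated) | CCCCB(CCCC)O/C(N1[C@H](Cc2ccccc2)COC1=O)=C\OCc1ccccc1 | intermediate
9 | dibutylboron aldolate of 10 (not isolated) | CCCCB(CCCC)O[C@@H](c1ccc(OCOC)c(OCc2ccccc2)c1)[C@@H](OCc1ccccc1)C(=O)N1[C@H](Cc2ccccc2)COC1=O | intermediate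
10 | (R)-4-benzyl-3-[(2R,3S)-2-(benzyloxy)-3-[3-(benzyloxy)-4-(methoxymethoxy)phenyl]-3-hydroxypropanoyl]oxazolidin-2-one | O[C@@H](c1ccc(OCOC)c(OCc2ccccc2)c1)[C@@H](OCc1ccccc1)C(=O)N1[C@H](Cc2ccccc2)COC1=O | intermediate
11 | (R)-4-benzyl-3-[(2R,3S)-2-(benzyloxy)-3-[3-(benzyloxy)-4-(methoxymethoxy)phenyl]-3-(triethylsilyloxy)propanoyl]oxazolidin-2-one | CC[Si](CC)(CC)O[C@@H](c1ccc(OCOC)c(OCc2ccccc2)c1)[C@@H](OCc1ccccc1)C(=O)N1[C@H](Cc2ccccc2)COC1=O | intermediate
12 | (2S,3S)-2-(benzyloxy)-3-[3-(benzyloxy)-4-(methoxymethoxy)phenyl]-3-(triethylsilyloxy)propan-1-ol | CC[Si](CC)(CC)O[C@@H](c1ccc(OCOC)c(OCc2ccccc2)c1)[C@@H](OCc1ccccc1)CO | intermediate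
13 | (2S,3S)-2-(benzyloxy)-3-[3-(benzyloxy)-4-(methoxymethoxy)phenyl]-3-(triethylsilyloxy)propyl trifluoromethanesulfonate | CC[Si](CC)(CC)O[C@@H](c1ccc(OCOC)c(OCc2ccccc2)c1)[C@@H](OCc1ccccc1)COS(=O)(=O)C(F)(F)F | intermediate
14 | [(4S,5S)-4-(benzyloxy)-5-[3-(benzyloxy)-4-(methoxymethoxy)phenyl]-5-(triethylsilyloxy)pent-1-yn-1-yl]trimethylsilane (not isolated) | CC[Si](CC)(CC)O[C@@H](c1ccc(OCOC)c(OCc2ccccc2)c1)[C@@H](OCc1ccccc1)CC#C[Si](C)(C)C | intermediate
15 | (4S,5S)-4-(benzyloxy)-5-[3-(benzyloxy)-4-(methoxymethoxy)phenyl]-5-(triethylsilyloxy)pent-1-yne | CC[Si](CC)(CC)O[C@@H](c1ccc(OCOC)c(OCc2ccccc2)c1)[C@@H](OCc1ccccc1)CC#C | intermediate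
16 | lithium acetylide of 15 (not isolated) | CC[Si](CC)(CC)O[C@@H](c1ccc(OCOC)c(OCc2ccccc2)c1)[C@@H](OCc1ccccc1)CC#C[Li] | intermediate
17 | lithium ynolate from 16 (not isolated) | CC[Si](CC)(CC)O[C@@H](c1ccc(OCOC)c(OCc2ccccc2)c1)[C@@H](OCc1ccccc1)CC#CO[Li] | intermediate
18 | (4S,5S)-4-(benzyloxy)-5-[3-(benzyloxy)-4-(methoxymethoxy)phenyl]-5-(triethylsilyloxy)-1-(triisopropylsilyloxy)pent-1-yne | CC[Si](CC)(CC)O[C@@H](c1ccc(OCOC)c(OCc2ccccc2)c1)[C@@H](OCc1ccccc1)CC#CO[Si](C(C)C)(C(C)C)C(C)C | intermediate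
19 | 3-ethoxycyclobut-2-en-1-one | CCOC1=CC(=O)C1 | starting material
20 | cyclobutane-1,3-dione (reacts as its enol, 3-hydroxycyclobut-2-en-1-one) | O=C1CC(=O)C1 | intermediate
21 | 3-(methoxymethoxy)cyclobut-2-en-1-one | O=C1C=C(OCOC)C1 | intermediate
22 | 3-(methoxymethoxy)buta-1,3-dien-1-one, the vinylketene (not isolated) | C=C(OCOC)C=C=O | intermediate
23 | 2-(chain)-3-(triisopropylsilyloxy)-4-[1-(methoxymethoxy)vinyl]cyclobut-2-en-1-one, both C4 epimers (not isolated) | CC[Si](CC)(CC)O[C@@H](c1ccc(OCOC)c(OCc2ccccc2)c1)[C@@H](OCc1ccccc1)CC1=C(O[Si](C(C)C)(C(C)C)C(C)C)C(C(=C)OCOC)C1=O | intermediate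
24 | dienylketene from ring opening of 23 (not isolated) | CC[Si](CC)(CC)O[C@@H](c1ccc(OCOC)c(OCc2ccccc2)c1)[C@@H](OCc1ccccc1)CC(=C=O)C(O[Si](C(C)C)(C(C)C)C(C)C)=CC(=C)OCOC | intermediate
25 | cyclohexa-2,4-dienone tautomer of 26 (not isolated) | CC[Si](CC)(CC)O[C@@H](c1ccc(OCOC)c(OCc2ccccc2)c1)[C@@H](OCc1ccccc1)CC1=C(O[Si](C(C)C)(C(C)C)C(C)C)C=C(OCOC)CC1=O | intermediate
26 | 2-[(2S,3S)-2-(benzyloxy)-3-[3-(benzyloxy)-4-(methoxymethoxy)phenyl]-3-(triethylsilyloxy)propyl]-5-(methoxymethoxy)-3-(triisopropylsilyloxy)phenol | CC[Si](CC)(CC)O[C@@H](c1ccc(OCOC)c(OCc2ccccc2)c1)[C@@H](OCc1ccccc1)Cc1c(O)cc(OCOC)cc1O[Si](C(C)C)(C(C)C)C(C)C | intermediate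
27 | 2-[(2S,3S)-2-(benzyloxy)-3-[3-(benzyloxy)-4-(methoxymethoxy)phenyl]-3-hydroxypropyl]-5-(methoxymethoxy)-3-(triisopropylsilyloxy)phenol | O[C@@H](c1ccc(OCOC)c(OCc2ccccc2)c1)[C@@H](OCc1ccccc1)Cc1c(O)cc(OCOC)cc1O[Si](C(C)C)(C(C)C)C(C)C | intermediate
28 | (2R,3S)-3-(benzyloxy)-2-[3-(benzyloxy)-4-(methoxymethoxy)phenyl]-7-(methoxymethoxy)-5-(triisopropylsilyloxy)chromane | COCOc1cc(O[Si](C(C)C)(C(C)C)C(C)C)c2c(c1)O[C@H](c1ccc(OCOC)c(OCc3ccccc3)c1)[C@@H](OCc1ccccc1)C2 | intermediate
29 | (2R,3S)-3-(benzyloxy)-2-[3-(benzyloxy)-4-hydroxyphenyl]-5-(triisopropylsilyloxy)chroman-7-ol | Oc1cc(O[Si](C(C)C)(C(C)C)C(C)C)c2c(c1)O[C@H](c1ccc(O)c(OCc3ccccc3)c1)[C@@H](OCc1ccccc1)C2 | intermediate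
30 | 3,4,5-tris(benzyloxy)benzoic acid | OC(=O)c1cc(OCc2ccccc2)c(OCc2ccccc2)c(OCc2ccccc2)c1 | starting material
31 | 7,4'-bis[3,4,5-tris(benzyloxy)benzoate] of 29 (5-O-TIPS, 3-O-Bn, 3'-O-Bn) | O=C(Oc1cc(O[Si](C(C)C)(C(C)C)C(C)C)c2c(c1)O[C@H](c1ccc(OC(=O)c3cc(OCc4ccccc4)c(OCc4ccccc4)c(OCc4ccccc4)c3)c(OCc3ccccc3)c1)[C@@H](OCc1ccccc1)C2)c1cc(OCc2ccccc2)c(OCc2ccccc2)c(OCc2ccccc2)c1 | intermediate
32 | 5-hydroxy analogue of 31 (3-O-Bn, 3'-O-Bn, hexa-O-benzyl digallate) | O=C(Oc1cc(O)c2c(c1)O[C@H](c1ccc(OC(=O)c3cc(OCc4ccccc4)c(OCc4ccccc4)c(OCc4ccccc4)c3)c(OCc3ccccc3)c1)[C@@H](OCc1ccccc1)C2)c1cc(OCc2ccccc2)c(OCc2ccccc2)c(OCc2ccccc2)c1 | intermediate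
33 | catechin 7,4'-di-O-gallate | O=C(Oc1cc(O)c2c(c1)O[C@H](c1ccc(OC(=O)c3cc(O)c(O)c(O)c3)c(O)c1)[C@@H](O)C2)c1cc(O)c(O)c(O)c1 | target

## Step count and risks

Total step count: 18. Longest linear sequence: 15 steps (steps 1, 2, 4 to 9 and 12 to 18).

**Steps most likely to fail**

1. Step 12 (benzannulation). The vinylogous-ester cyclobutenone may open too slowly. At the temperature then needed, the siloxyalkyne could isomerise to a silylketene, or the product phenol could be acylated by excess vinylketene.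
   Fallback: generate the same vinylketene at room temperature by photochemical Wolff rearrangement instead of thermal ring opening. It sets out from siloxyalkyne 18 and commercial butane-2,3-dione. The dione is converted with KN(SiMe3)2 and MOMCl into 3-(methoxymethoxy)but-3-en-2-one F1. Its methyl group is trifluoroacetylated (LiN(SiMe3)2, CF3CO2CH2CF3) to 1,1,1-trifluoro-5-(methoxymethoxy)hex-5-ene-2,4-dione F2. Deacylative diazo transfer (MsN3, Et3N, H2O, MeCN) then gives 1-diazo-3-(methoxymethoxy)but-3-en-2-one F3. Irradiation of F3 with 18 in CH2Cl2 at room temperature, then warming to 80 °C, should pass through 22, 23, 24 and 25 and come back to the route at phenol 26.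

2. Step 14 (Mitsunobu closure). The activated benzylic oxyphosphonium, para to an alkoxy group, may ionise. That would cause loss of inversion fidelity at C2, or elimination to the enol ether.
   Fallback: give up configuration transfer and close ring C through the benzylic cation under substrate control. It sets out from alcohol 27, which is treated with a catalytic sulfonic acid (camphorsulfonic acid, CH2Cl2, 0 °C, molecular sieves). The cation should be trapped by the 8a-OH to give the 2,3-trans flavan, in which the aryl and benzyloxy groups are both pseudo-equatorial, whatever the configuration of the carbinol. It comes back at flavan 28 and makes no new compound; partial MOM loss would be harmless because step 15 removes both MOM groups.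

3. Step 9 (siloxyalkyne formation). Oxygen transfer to the acetylide may be incomplete, the ynolate may be silylated on carbon, or the siloxyalkyne may hydrolyse during purification.
   Fallback: reach the ynolate through an alkynyl ester instead of peroxide oxidation. It sets out from lithium acetylide 16, which is treated with PhI(O2CPh)2 in THF at −78 °C to give (4S,5S)-4-(benzyloxy)-5-[3-(benzyloxy)-4-(methoxymethoxy)phenyl]-5-(triethylsilyloxy)pent-1-yn-1-yl benzoate F4. Two equivalents of MeLi cleave the benzoate to regenerate ynolate 17, which is silylated with TIPSOTf, coming back to the route at siloxyalkyne 18.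

## Further compounds

F1 | step 12 | 3-(methoxymethoxy)but-3-en-2-one | CC(=O)C(=C)OCOC
F2 | step 12 | 1,1,1-trifluoro-5-(methoxymethoxy)hex-5-ene-2,4-dione | O=C(CC(=O)C(=C)OCOC)C(F)(F)F
F3 | step 12 | 1-diazo-3-(methoxymethoxy)but-3-en-2-one | [N-]=[N+]=CC(=O)C(=C)OCOC
F0 | step 14 | none | none
F4 | step 9 | (4S,5S)-4-(benzyloxy)-5-[3-(benzyloxy)-4-(methoxymethoxy)phenyl]-5-(triethylsilyloxy)pent-1-yn-1-yl benzoate | CC[Si](CC)(CC)O[C@@H](c1ccc(OCOC)c(OCc2ccccc2)c1)[C@@H](OCc1ccccc1)CC#COC(=O)c1ccccc1
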